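**Strategy.** Both end groups are traced to one building block, (R)-4-silyloxy-2,6,6-trimethylcyclohexenyl triflate 8, joined to a C10 dialdehyde by two Wittig reactions. Everything rests on closing that ring between C4' (ring B; the CH2 next to the carbinol C3') and C5' (the methyl-bearing carbon). The acyclic precursor 6 is an ethyl ketone whose carbonyl C6' is flanked by the quaternary C1', so only C5' can enolise. Its enolate displaces chloride from C4', which with C3' comes from (S)-epichlorohydrin. In the same flask a second enolisation at C5' and O-triflation fix the tetrasubstituted C5'=C6' alkene. Sonogashira coupling of 8 gives the acetylenic end (ring A), B-alkyl Suzuki coupling the 7',8'-dihydro end (ring B).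

Key step: step 4

Remark: locants C1'–C6' name the atoms of the 7',8'-dihydro ring (ring B) and C1–C6 those of the acetylenic ring (ring A), also in intermediates; compounds 1, 2, 9 and 18 are taken as commercial; TBS = tert-butyldimethylsilyl; polyenes are handled under argon in dim light.

**Step 1**
Reactants: 1 isobutyronitrile; 2 (S)-epichlorohydrin
Product: 3 (S)-5-chloro-4-hydroxy-2,2-dimethylpentanenitrile
Conditions: LiN(i-Pr)2 (1.05 equiv), THF, −78 °C; then 2 (1.2 equiv), −78 → −20 °C; AcOH quench at −20 °C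
Reagents that add atoms: none
Why: SN2 opening of the epoxide at its unsubstituted carbon by the α-lithiated nitrile (nitrile-anion alkylation; no second α-hydrogen, so no cyclopropane can form) leaves the stereocentre of 2 untouched, so (S)-2 should give (S)-3, and the cold acidic quench should keep the chlorohydrin from closing to an epoxide.

**Step 2**
Reactants: 3 (S)-5-chloro-4-hydroxy-2,2-dimethylpentanenitrile
Product: 4 (S)-4-[(tert-butyldimethylsilyl)oxy]-5-chloro-2,2-dimethylpentanenitrile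
Conditions: TBSCl (1.3 equiv), imidazole (2.5 equiv), DMF, 25 °C
Reagents that add atoms: tert-butyldimethylsilyl chloride CC(C)(C)[Si](C)(C)Cl
Why: Imidazole-promoted O-silylation of the secondary alcohol (silyl ether protection) masks the oxygen that would otherwise displace the neighbouring chloride under the basic conditions of steps 3 and 4, and the stereocentre is not touched.

**Step 3**
Reactants: 4 (S)-4-[(tert-butyldimethylsilyl)oxy]-5-chloro-2,2-dimethylpentanenitrile
Product: 6 (S)-6-[(tert-butyldimethylsilyl)oxy]-7-chloro-4,4-dimethylheptan-3-one, via ketimine 5 (not isolated)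
Conditions: EtLi (1.2 equiv), Et2O, −78 → −30 °C; then AcOH–NaOAc buffer (pH 4.5), THF–H2O, 25 °C
Reagents that add atoms: ethyllithium [Li]CC; water O
Why: 1,2-Addition of the organolithium to the nitrile stops at the N-lithio ketimine (the nitrile has no α-hydrogen), the low temperature should keep this anion from attacking the primary chloride, and buffered hydrolysis of the ketimine should give the ethyl ketone without loss of the silyl ether.

**Step 4**
Reactants: 6 (S)-6-[(tert-butyldimethylsilyl)oxy]-7-chloro-4,4-dimethylheptan-3-one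
Product: 8 (R)-4-[(tert-butyldimethylsilyl)oxy]-2,6,6-trimethylcyclohex-1-en-1-yl trifluoromethanesulfonate, via cyclohexanone 7 (not isolated)
Conditions: KN(SiMe3)2 (1.05 equiv), THF (0.02 M), −78 → 45 °C; then KN(SiMe3)2 (1.2 equiv), −78 → 0 °C; PhNTf2 (1.3 equiv), −78 → 0 °C
Reagents that add atoms: N-phenylbis(trifluoromethanesulfonimide) O=S(=O)(N(c1ccccc1)S(=O)(=O)C(F)(F)F)C(F)(F)F
Why: KN(SiMe3)2 removes one of the only acidic α-hydrogens of 6 (at C5', because C1' on the other side of the C6' carbonyl is quaternary) and the potassium enolate displaces chloride from the primary C4' in an intramolecular SN2 C-alkylation that forms the C4'–C5' bond. The closest known reaction type is the base-mediated cyclisation of gem-dimethyl-blocked 6-halohexan-2-ones to 2,2-dimethylcyclohexanones (intramolecular ketone enolate alkylation). The six-membered ring closes in the 6-(enolendo)-exo-tet mode, which is stereoelectronically favoured. The C3' stereocentre comes unchanged from 2, and the new C5' centre forms as an epimer mixture that is erased when the second equivalent of base enolises 7, again only towards C5', and PhNTf2 O-sulfonylates this enolate to fix the tetrasubstituted C5'=C6' alkene (enol triflate formation). The step needs C- over O-alkylation and ring closure over intermolecular alkylation, which the soft primary chloride, the favoured closure mode, high dilution and the gem-dimethyl effect of C1' should secure, while portionwise base keeps excess amide away from the chloride.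

**Step 5**
Reactants: 8 (R)-4-[(tert-butyldimethylsilyl)oxy]-2,6,6-trimethylcyclohex-1-en-1-yl trifluoromethanesulfonate; 9 (E)-3-methylpent-2-en-4-yn-1-ol
Product: 10 (E)-5-{(R)-4-[(tert-butyldimethylsilyl)oxy]-2,6,6-trimethylcyclohex-1-en-1-yl}-3-methylpent-2-en-4-yn-1-ol
Conditions: Pd(PPh3)4 (5 mol %), CuI (10 mol %), i-Pr2NH, DMF, 50 °C
Reagents that add atoms: none
Why: Sonogashira coupling (zerovalent palladium with CuI co-catalysis) of the enol triflate with the terminal alkyne forms the C6–C7 bond of ring A, and the E geometry of 9, the free primary alcohol and the silyl ether should all survive.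

**Step 6**
Reactants: 10 (E)-5-{(R)-4-[(tert-butyldimethylsilyl)oxy]-2,6,6-trimethylcyclohex-1-en-1-yl}-3-methylpent-2-en-4-yn-1-ol
Product: 12 tributyl[(E)-5-{(R)-4-[(tert-butyldimethylsilyl)oxy]-2,6,6-trimethylcyclohex-1-en-1-yl}-3-methylpent-2-en-4-yn-1-yl]phosphonium bromide, via allylic bromide 11 (not isolated)
Conditions: NBS (1.2 equiv), Me2S (1.3 equiv), CH2Cl2, −30 → 0 °C; then PBu3 (1.1 equiv), MeCN, 25 °C
Reagents that add atoms: N-bromosuccinimide O=C1CCC(=O)N1Br; tributylphosphine CCCCP(CCCC)CCCC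
Why: Corey–Kim bromination converts the primary allylic alcohol into the bromide by SN2 displacement of an alkoxysulfonium ion without a free allyl cation, so the 9E geometry should be kept, and SN2 quaternisation with PBu3 then gives the phosphonium salt, chosen as the tributyl salt because allylic trialkylphosphonium ylides are E-selective.

**Step 7**
Reactants: 9 (E)-3-methylpent-2-en-4-yn-1-ol
Product: 13 (E)-3-methylpenta-2,4-dien-1-ol
Conditions: H2 (1 atm), Pd on CaCO3 poisoned with Pb(OAc)2 (Lindlar catalyst), quinoline, EtOAc, 0 °C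
Reagents that add atoms: none
Why: Lindlar semi-hydrogenation should reduce only the terminal alkyne to the vinyl group and leave the trisubstituted E alkene and the allylic alcohol untouched.

**Step 8**
Reactants: 13 (E)-3-methylpenta-2,4-dien-1-ol; 8 (R)-4-[(tert-butyldimethylsilyl)oxy]-2,6,6-trimethylcyclohex-1-en-1-yl trifluoromethanesulfonate
Product: 15 (E)-5-{(R)-4-[(tert-butyldimethylsilyl)oxy]-2,6,6-trimethylcyclohex-1-en-1-yl}-3-methylpent-2-en-1-ol, via alkylborane 14 (not isolated)
Conditions: 13 (1.5 equiv), 9-BBN-H (3.3 equiv), THF, 0 → 25 °C; then 8 (1.0 equiv), PdCl2(dppf) (5 mol %), AsPh3 (5 mol %), 3 M aq. K3PO4, DMF, 50 °C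
Reagents that add atoms: none
Why: The first equivalent of 9-BBN-H masks the hydroxyl as a B-alkoxyborane, the second hydroborates the terminal vinyl group anti-Markovnikov (the trisubstituted alkene is too hindered), and B-alkyl Suzuki–Miyaura coupling of the primary alkylborane with enol triflate 8 forms the C6'–C7' bond while the aqueous base frees the alcohol, with the E geometry of 13 retained.

**Step 9**
Reactants: 15 (E)-5-{(R)-4-[(tert-butyldimethylsilyl)oxy]-2,6,6-trimethylcyclohex-1-en-1-yl}-3-methylpent-2-en-1-ol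
Product: 17 tributyl[(E)-5-{(R)-4-[(tert-butyldimethylsilyl)oxy]-2,6,6-trimethylcyclohex-1-en-1-yl}-3-methylpent-2-en-1-yl]phosphonium bromide, via allylic bromide 16 (not isolated)
Conditions: NBS (1.2 equiv), Me2S (1.3 equiv), CH2Cl2, −30 → 0 °C; then PBu3 (1.1 equiv), MeCN, 25 °C
Reagents that add atoms: N-bromosuccinimide O=C1CCC(=O)N1Br; tributylphosphine CCCCP(CCCC)CCCC
Why: Corey–Kim bromination followed by SN2 quaternisation, as in step 6, should give the allylic phosphonium salt with the C9'=C10' E geometry and the secondary silyl ether intact.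

**Step 10**
Reactants: 17 tributyl[(E)-5-{(R)-4-[(tert-butyldimethylsilyl)oxy]-2,6,6-trimethylcyclohex-1-en-1-yl}-3-methylpent-2-en-1-yl]phosphonium bromide; 18 (2E,4E,6E)-2,7-dimethylocta-2,4,6-trienedial
Product: 19 (2E,4E,6E,8E,10E)-13-{(R)-4-[(tert-butyldimethylsilyl)oxy]-2,6,6-trimethylcyclohex-1-en-1-yl}-2,7,11-trimethyltrideca-2,4,6,8,10-pentaenal
Conditions: KOtBu (1.0 equiv), THF, −78 °C; ylide added to 18 (2.5 equiv), THF, −78 → 0 °C
Reagents that add atoms: none
Why: Wittig reaction of the allylic tributylphosphonium ylide, a class that gives mainly E alkenes, with an excess of the symmetrical dialdehyde should stop at mono-olefination and form the C11'=C12' bond, and the preformed ylide at low temperature should keep the C9'=C10' geometry.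

**Step 11**
Reactants: 12 tributyl[(E)-5-{(R)-4-[(tert-butyldimethylsilyl)oxy]-2,6,6-trimethylcyclohex-1-en-1-yl}-3-methylpent-2-en-4-yn-1-yl]phosphonium bromide; 19 (2E,4E,6E,8E,10E)-13-{(R)-4-[(tert-butyldimethylsilyl)oxy]-2,6,6-trimethylcyclohex-1-en-1-yl}-2,7,11-trimethyltrideca-2,4,6,8,10-pentaenal
Product: 20 (3R,3'R)-3,3'-bis[(tert-butyldimethylsilyl)oxy]-7,8-didehydro-7',8'-dihydro-β,β-carotene (all-E)
Conditions: KOtBu (1.05 equiv), THF, −78 °C; then 19, −78 → 0 °C
Reagents that add atoms: none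
Why: Wittig reaction of the conjugated tributylphosphonium ylide with the C25 aldehyde forms the C11=C12 bond, mainly as the E isomer, and completes the C40 skeleton, and a minor 11Z isomer should be removable by chromatography or crystallisation.

**Step 12**
Reactants: 20 (3R,3'R)-3,3'-bis[(tert-butyldimethylsilyl)oxy]-7,8-didehydro-7',8'-dihydro-β,β-carotene
Product: 21 (3R,3'R)-7,8-didehydro-7',8'-dihydro-β,β-carotene-3,3'-diol (CNP0178054.1)
Conditions: Bu4NF (4 equiv), THF, 0 → 25 °C
Reagents that add atoms: none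
Why: Fluoride-mediated desilylation (formation of the strong Si–F bond) should free both secondary alcohols under non-acidic conditions that the polyene and the enyne tolerate, with both stereocentres untouched.

**Compound list**

1 | isobutyronitrile | CC(C)C#N | starting material
2 | (S)-epichlorohydrin | ClC[C@@H]1CO1 | starting material
3 | (S)-5-chloro-4-hydroxy-2,2-dimethylpentanenitrile | N#CC(C)(C)C[C@H](O)CCl | intermediate
4 | (S)-4-[(tert-butyldimethylsilyl)oxy]-5-chloro-2,2-dimethylpentanenitrile | N#CC(C)(C)C[C@H](O[Si](C)(C)C(C)(C)C)CCl | intermediate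
5 | (S)-6-[(tert-butyldimethylsilyl)oxy]-7-chloro-4,4-dimethylheptan-3-imine | CCC(=N)C(C)(C)C[C@H](O[Si](C)(C)C(C)(C)C)CCl | intermediate
6 | (S)-6-[(tert-butyldimethylsilyl)oxy]-7-chloro-4,4-dimethylheptan-3-one | CCC(=O)C(C)(C)C[C@H](O[Si](C)(C)C(C)(C)C)CCl | intermediate
7 | (4R)-4-[(tert-butyldimethylsilyl)oxy]-2,2,6-trimethylcyclohexan-1-one (mixture of C6 epimers) | CC1C[C@@H](O[Si](C)(C)C(C)(C)C)CC(C)(C)C1=O | intermediate
8 | (R)-4-[(tert-butyldimethylsilyl)oxy]-2,6,6-trimethylcyclohex-1-en-1-yl trifluoromethanesulfonate | CC1=C(OS(=O)(=O)C(F)(F)F)C(C)(C)C[C@H](O[Si](C)(C)C(C)(C)C)C1 | intermediate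
9 | (E)-3-methylpent-2-en-4-yn-1-ol | C#C/C(C)=C/CO | starting material
10 | (E)-5-{(R)-4-[(tert-butyldimethylsilyl)oxy]-2,6,6-trimethylcyclohex-1-en-1-yl}-3-methylpent-2-en-4-yn-1-ol | CC1=C(C#C/C(C)=C/CO)C(C)(C)C[C@H](O[Si](C)(C)C(C)(C)C)C1 | intermediate
11 | {[(R)-4-[(E)-5-bromo-3-methylpent-3-en-1-yn-1-yl]-3,5,5-trimethylcyclohex-3-en-1-yl]oxy}(tert-butyl)dimethylsilane | CC1=C(C#C/C(C)=C/CBr)C(C)(C)C[C@H](O[Si](C)(C)C(C)(C)C)C1 | intermediate
12 | tributyl[(E)-5-{(R)-4-[(tert-butyldimethylsilyl)oxy]-2,6,6-trimethylcyclohex-1-en-1-yl}-3-methylpent-2-en-4-yn-1-yl]phosphonium bromide | CC1=C(C#C/C(C)=C/C[P+](CCCC)(CCCC)CCCC)C(C)(C)C[C@H](O[Si](C)(C)C(C)(C)C)C1.[Br-] | intermediate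
13 | (E)-3-methylpenta-2,4-dien-1-ol | C=C/C(C)=C/CO | intermediate
14 | 9-[(E)-5-(9-borabicyclo[3.3.1]nonan-9-yloxy)-3-methylpent-3-en-1-yl]-9-borabicyclo[3.3.1]nonane | C/C(CCB1C2CCCC1CCC2)=C\COB1C2CCCC1CCC2 | intermediate
15 | (E)-5-{(R)-4-[(tert-butyldimethylsilyl)oxy]-2,6,6-trimethylcyclohex-1-en-1-yl}-3-methylpent-2-en-1-ol | CC1=C(CC/C(C)=C/CO)C(C)(C)C[C@H](O[Si](C)(C)C(C)(C)C)C1 | intermediate
16 | {[(R)-4-[(E)-5-bromo-3-methylpent-3-en-1-yl]-3,5,5-trimethylcyclohex-3-en-1-yl]oxy}(tert-butyl)dimethylsilane | CC1=C(CC/C(C)=C/CBr)C(C)(C)C[C@H](O[Si](C)(C)C(C)(C)C)C1 | intermediate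
17 | tributyl[(E)-5-{(R)-4-[(tert-butyldimethylsilyl)oxy]-2,6,6-trimethylcyclohex-1-en-1-yl}-3-methylpent-2-en-1-yl]phosphonium bromide | CC1=C(CC/C(C)=C/C[P+](CCCC)(CCCC)CCCC)C(C)(C)C[C@H](O[Si](C)(C)C(C)(C)C)C1.[Br-] | intermediate
18 | (2E,4E,6E)-2,7-dimethylocta-2,4,6-trienedial | O=C/C(C)=C/C=C/C=C(C)/C=O | starting material
19 | (2E,4E,6E,8E,10E)-13-{(R)-4-[(tert-butyldimethylsilyl)oxy]-2,6,6-trimethylcyclohex-1-en-1-yl}-2,7,11-trimethyltrideca-2,4,6,8,10-pentaenal | O=C/C(C)=C/C=C/C=C(C)/C=C/C=C(\C)CCC1=C(C)C[C@@H](O[Si](C)(C)C(C)(C)C)CC1(C)C | intermediate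
20 | (3R,3'R)-3,3'-bis[(tert-butyldimethylsilyl)oxy]-7,8-didehydro-7',8'-dihydro-β,β-carotene | CC1=C(C#C/C(C)=C/C=C/C(C)=C/C=C/C=C(C)/C=C/C=C(\C)CCC2=C(C)C[C@@H](O[Si](C)(C)C(C)(C)C)CC2(C)C)C(C)(C)C[C@H](O[Si](C)(C)C(C)(C)C)C1 | intermediate
21 | (3R,3'R)-7,8-didehydro-7',8'-dihydro-β,β-carotene-3,3'-diol | CC1=C(C#C/C(C)=C/C=C/C(C)=C/C=C/C=C(C)/C=C/C=C(\C)CCC2=C(C)C[C@@H](O)CC2(C)C)C(C)(C)C[C@H](O)C1 | target

**Count**

Total steps: 12. Longest linear sequence: 9 steps (steps 1, 2, 3, 4, 8, 9, 10, 11, 12).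

**Steps most likely to fail**

Step 4. The SN2 displacement at the β-silyloxy primary chloride may be slow, so that O-alkylation to the six-membered cyclic enol ether or intermolecular alkylation competes, and the second enolisation of the hindered ketone may stay incomplete before triflation. The fallback sets out from 1, comes back at 7 and joins the same two ring atoms by ring-closing metathesis. Lithiated 1 opens (R)-2-vinyloxirane at its CH2 group to give (S)-4-hydroxy-2,2-dimethylhex-5-enenitrile F1. Silylation (TBSCl, imidazole) gives (S)-4-[(tert-butyldimethylsilyl)oxy]-2,2-dimethylhex-5-enenitrile F2. Addition of isopropenylmagnesium bromide (CuBr catalyst, THF) and buffered hydrolysis give (S)-6-[(tert-butyldimethylsilyl)oxy]-2,4,4-trimethylocta-1,7-dien-3-one F3. Second-generation Grubbs catalyst (CH2Cl2, 40 °C) closes the ring to (S)-4-[(tert-butyldimethylsilyl)oxy]-2,6,6-trimethylcyclohex-2-en-1-one F4. Hydrogenation (H2, Pd on carbon, EtOAc) saturates the enone to 7, which is then isolated and triflated on its own (KN(SiMe3)2, PhNTf2) to 8.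

Step 8. Transmetalation and reductive elimination at the enol triflate, which is flanked by the gem-dimethyl carbon and the methyl-bearing carbon, may be slower than protodeboronation of 14 or hydrolysis of 8, and incomplete masking of the hydroxyl may consume the borane. The fallback sets out from 8, comes back at 15 and builds the side chain stepwise. Iron-catalysed alkyl–alkenyl coupling of 8 with [2-(2-methyl-1,3-dioxolan-2-yl)ethyl]magnesium bromide (Fe(acac)3, THF–NMP, −20 °C) gives tert-butyldimethyl{[(R)-3,5,5-trimethyl-4-[2-(2-methyl-1,3-dioxolan-2-yl)ethyl]cyclohex-3-en-1-yl]oxy}silane F5. Mild deketalisation (pyridinium tosylate, acetone–H2O) gives 4-{(R)-4-[(tert-butyldimethylsilyl)oxy]-2,6,6-trimethylcyclohex-1-en-1-yl}butan-2-one F6. Horner–Wadsworth–Emmons olefination (triethyl phosphonoacetate, NaH, THF) and separation of the E isomer give ethyl (E)-5-{(R)-4-[(tert-butyldimethylsilyl)oxy]-2,6,6-trimethylcyclohex-1-en-1-yl}-3-methylpent-2-enoate F7. Reduction with i-Bu2AlH (CH2Cl2, −78 °C) gives 15.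

Step 11. The ylide from 12 is an allyl-type anion delocalised over C9–C11 and into the enyne, so rotation about C9–C10 may erode the 9E geometry, and E/Z control at the new C11=C12 bond may be poor. The fallback sets out from 10 and 19, comes back at 20 and reverses the polarity of the last olefination so that the ring A enyne never passes through a carbanion. Oxidation of 10 with MnO2 (CH2Cl2) gives (E)-5-{(R)-4-[(tert-butyldimethylsilyl)oxy]-2,6,6-trimethylcyclohex-1-en-1-yl}-3-methylpent-2-en-4-ynal F8. Reduction of 19 with NaBH4 (MeOH–THF, 0 °C) gives (2E,4E,6E,8E,10E)-13-{(R)-4-[(tert-butyldimethylsilyl)oxy]-2,6,6-trimethylcyclohex-1-en-1-yl}-2,7,11-trimethyltrideca-2,4,6,8,10-pentaen-1-ol F9. Bromination and quaternisation as in step 6 (NBS, Me2S; PBu3) give tributyl[(2E,4E,6E,8E,10E)-13-{(R)-4-[(tert-butyldimethylsilyl)oxy]-2,6,6-trimethylcyclohex-1-en-1-yl}-2,7,11-trimethyltrideca-2,4,6,8,10-pentaen-1-yl]phosphonium bromide F10. Wittig reaction of its ylide (KOtBu, THF, −78 → 0 °C) with F8 gives 20.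

**Further compounds**

F1 | step 4 | (S)-4-hydroxy-2,2-dimethylhex-5-enenitrile | N#CC(C)(C)C[C@H](O)C=C
F2 | step 4 | (S)-4-[(tert-butyldimethylsilyl)oxy]-2,2-dimethylhex-5-enenitrile | N#CC(C)(C)C[C@H](O[Si](C)(C)C(C)(C)C)C=C
F3 | step 4 | (S)-6-[(tert-butyldimethylsilyl)oxy]-2,4,4-trimethylocta-1,7-dien-3-one | C=C(C)C(=O)C(C)(C)C[C@H](O[Si](C)(C)C(C)(C)C)C=C
F4 | step 4 | (S)-4-[(tert-butyldimethylsilyl)oxy]-2,6,6-trimethylcyclohex-2-en-1-one | CC1=C[C@@H](O[Si](C)(C)C(C)(C)C)CC(C)(C)C1=O
F5 | step 8 | tert-butyldimethyl{[(R)-3,5,5-trimethyl-4-[2-(2-methyl-1,3-dioxolan-2-yl)ethyl]cyclohex-3-en-1-yl]oxy}silane | CC1=C(CCC2(C)OCCO2)C(C)(C)C[C@H](O[Si](C)(C)C(C)(C)C)C1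
F6 | step 8 | 4-{(R)-4-[(tert-butyldimethylsilyl)oxy]-2,6,6-trimethylcyclohex-1-en-1-yl}butan-2-one | CC1=C(CCC(C)=O)C(C)(C)C[C@H](O[Si](C)(C)C(C)(C)C)C1
F7 | step 8 | ethyl (E)-5-{(R)-4-[(tert-butyldimethylsilyl)oxy]-2,6,6-trimethylcyclohex-1-en-1-yl}-3-methylpent-2-enoate | CC1=C(CC/C(C)=C/C(=O)OCC)C(C)(C)C[C@H](O[Si](C)(C)C(C)(C)C)C1
F8 | step 11 | (E)-5-{(R)-4-[(tert-butyldimethylsilyl)oxy]-2,6,6-trimethylcyclohex-1-en-1-yl}-3-methylpent-2-en-4-ynal | CC1=C(C#C/C(C)=C/C=O)C(C)(C)C[C@H](O[Si](C)(C)C(C)(C)C)C1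
F9 | step 11 | (2E,4E,6E,8E,10E)-13-{(R)-4-[(tert-butyldimethylsilyl)oxy]-2,6,6-trimethylcyclohex-1-en-1-yl}-2,7,11-trimethyltrideca-2,4,6,8,10-pentaen-1-ol | OC/C(C)=C/C=C/C=C(C)/C=C/C=C(\C)CCC1=C(C)C[C@@H](O[Si](C)(C)C(C)(C)C)CC1(C)C
F10 | step 11 | tributyl[(2E,4E,6E,8E,10E)-13-{(R)-4-[(tert-butyldimethylsilyl)oxy]-2,6,6-trimethylcyclohex-1-en-1-yl}-2,7,11-trimethyltrideca-2,4,6,8,10-pentaen-1-yl]phosphonium bromide | CCCC[P+](CCCC)(CCCC)C/C(C)=C/C=C/C=C(C)/C=C/C=C(\C)CCC1=C(C)C[C@@H](O[Si](C)(C)C(C)(C)C)CC1(C)C.[Br-]
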